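The dihydrofuran ring is taken apart at C7a–O1 and C3a–C3 together. O1 and C3 sit on the adjacent benzene carbons C7a and C3a, so an aryne spanning these two carbons can take up a three-atom O1–C2–C3 unit, a 2-oxy aldehyde whose C2 stereocenter comes from the chiral pool. In one operation the key step forges both bonds, closes the five-membered ring and sets C3 relative to C2. Its precursors are an ortho-silyl aryl triflate that carries a C4 chlorine to steer the addition and the acetyl group as a dioxolane, and the triethylsilyl ether of (R)-2-hydroxy-3-methylbut-3-enal, which the same fluoride unmasks in the flask.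

Key step: step 10

Remark: benzofuran numbering (O1, C2, C3, C3a, C4 to C7, C7a) is used for all intermediates; the annulation is assumed to give mainly the 2,3-trans alcohol 18, and any 2,3-cis isomer would be acylated with retention after step 11 to reach the same ester 22.

Step 1
Reactants: 1 1-(2-chloro-4-hydroxyphenyl)ethan-1-one
Product: 2 4-acetyl-3-chlorophenyl N-(propan-2-yl)carbamate
Conditions: i-PrNCO, Et3N (cat.), CH2Cl2, rt
Reagents that add atoms: isopropyl isocyanate, CC(C)N=C=O
Why: Amine-catalysed addition of the phenol to the isocyanate (carbamoylation) gives the NH carbamate that will direct lithiation and can later be removed without acid or strong nucleophiles.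

Step 2
Reactants: 2 4-acetyl-3-chlorophenyl N-(propan-2-yl)carbamate
Product: 3 3-chloro-4-(2-methyl-1,3-dioxolan-2-yl)phenyl N-(propan-2-yl)carbamate
Conditions: HOCH2CH2OH, HC(OEt)3, p-TsOH·H2O (cat.), 40 °C
Reagents that add atoms: ethylene glycol, OCCO
Why: Acid-catalysed ketalisation with the orthoester as dehydrating agent masks the enolisable acetyl group before the organolithium and fluoride steps, at a temperature at which the aryl carbamate should not be transferred to the diol.

Step 3
Reactants: 3 3-chloro-4-(2-methyl-1,3-dioxolan-2-yl)phenyl N-(propan-2-yl)carbamate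
Product: 6 3-chloro-4-(2-methyl-1,3-dioxolan-2-yl)-2-(trimethylsilyl)phenyl N-(propan-2-yl)carbamate, via N-silyl carbamate 4 (not isolated), via C-silylated N-silyl carbamate 5 (not isolated)
Conditions: TBSOTf, TMEDA, Et2O, 0 °C to rt; n-BuLi, −78 °C; TMSCl; aq. work-up
Reagents that add atoms: chlorotrimethylsilane, C[Si](C)(C)Cl
Why: Directed ortho-metalation: after transient N-silylation the carbamate directs n-BuLi to the ring position flanked by the carbamate oxygen and the chlorine, the most acidic C–H, and the aryllithium is trapped by TMSCl at −78 °C before it can lose LiCl, the N–Si bond being hydrolysed on work-up.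

Step 4
Reactants: 6 3-chloro-4-(2-methyl-1,3-dioxolan-2-yl)-2-(trimethylsilyl)phenyl N-(propan-2-yl)carbamate
Product: 8 3-chloro-4-(2-methyl-1,3-dioxolan-2-yl)-2-(trimethylsilyl)phenyl trifluoromethanesulfonate, via silyl phenol 7 (not isolated)
Conditions: DBU, Et2NH, MeCN, 40 °C; then PhNTf2, rt
Reagents that add atoms: N-phenylbis(trifluoromethanesulfonimide), O=S(=O)(N(c1ccccc1)S(=O)(=O)C(F)(F)F)C(F)(F)F
Why: One-pot carbamate cleavage and triflation: DBU deprotonates the NH so that isopropyl isocyanate is expelled (E1cB) and captured by Et2NH, and the phenoxide is then sulfonylated by PhNTf2, which gives the ortho-silyl aryl triflate without acid that would open the ketal.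

Step 5
Reactants: 9 methyl (4S)-2,2-dimethyl-1,3-dioxolane-4-carboxylate
Product: 11 2-[(4S)-2,2-dimethyl-1,3-dioxolan-4-yl]propan-2-ol, via methyl ketone 10 (not isolated)
Conditions: MeMgBr (2.5 equiv), THF, 0 °C to rt
Reagents that add atoms: methylmagnesium bromide, C[Mg]Br
Why: Double Grignard addition to the ester gives the tertiary alcohol, the intermediate ketone being consumed faster than it can enolise, so the dioxolane stereocenter is untouched.

Step 6
Reactants: 11 2-[(4S)-2,2-dimethyl-1,3-dioxolan-4-yl]propan-2-ol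
Product: 12 (4R)-2,2-dimethyl-4-(prop-1-en-2-yl)-1,3-dioxolane
Conditions: Burgess reagent, THF, 50 °C
Reagents that add atoms: none
Why: Burgess dehydration (syn elimination through the sulfamate ester) should remove one of the six methyl hydrogens in preference to the single hindered ring hydrogen and so give the isopropenyl group without acid that would endanger the acetonide; the descriptor becomes R only through the change in CIP priorities.

Step 7
Reactants: 12 (4R)-2,2-dimethyl-4-(prop-1-en-2-yl)-1,3-dioxolane
Product: 13 (2R)-3-methylbut-3-ene-1,2-diol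
Conditions: Dowex 50W (H+ form), MeOH–H2O, rt
Reagents that add atoms: none
Why: Acid-catalysed acetonide hydrolysis (acetal cleavage) frees the diol, and because neither C–O bond of the diol is broken the stereocenter is retained.

Step 8
Reactants: 13 (2R)-3-methylbut-3-ene-1,2-diol
Product: 14 (2R)-3-methyl-1,2-bis(triethylsilyloxy)but-3-ene
Conditions: TESCl, imidazole, DMF, 0 °C to rt
Reagents that add atoms: chlorotriethylsilane, CC[Si](Cl)(CC)CC
Why: Silyl ether formation on both hydroxyl groups with the silyl chloride and imidazole takes place at oxygen only, so the stereocenter is retained.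

Step 9
Reactants: 14 (2R)-3-methyl-1,2-bis(triethylsilyloxy)but-3-ene
Product: 15 (2R)-3-methyl-2-(triethylsilyloxy)but-3-enal
Conditions: (COCl)2, DMSO, CH2Cl2, −78 to −40 °C; i-Pr2NEt, −78 °C
Reagents that add atoms: none
Why: Swern oxidation applied directly to the bis-silyl ether: the chlorosulfonium salt reacts with the unhindered primary triethylsilyl ether and base-induced elimination gives the aldehyde while the secondary silyl ether survives, and the hindered amine and low temperature should keep the allylic α-stereocenter from enolising.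

Step 10
Reactants: 8 3-chloro-4-(2-methyl-1,3-dioxolan-2-yl)-2-(trimethylsilyl)phenyl trifluoromethanesulfonate; 15 (2R)-3-methyl-2-(triethylsilyloxy)but-3-enal
Product: 18 (2R,3S)-4-chloro-5-(2-methyl-1,3-dioxolan-2-yl)-2-(prop-1-en-2-yl)-2,3-dihydro-1-benzofuran-3-ol, via chloroaryne 16 (not isolated), via hydroxy aldehyde 17 (not isolated)
Conditions: CsF, 18-crown-6, THF, 0 °C to rt
Reagents that add atoms: none
Why: Proposed new method: Fluoride removes the trimethylsilyl group of 8 and triflate leaves to give chloroaryne 16, while the same fluoride cleaves the triethylsilyl ether of 15 and releases the alkoxide of 17 only gradually; the alkoxide oxygen adds to the aryne carbon that becomes C7a (C7a–O1) and the resulting C3a aryl anion adds to the neighbouring formyl group (C3a–C3). The closest known reaction types are aryne annulations in which an oxygen or nitrogen nucleophile adds and the aryl anion is captured by a tethered carbonyl group (for example xanthene and xanthone formation from salicylaldehydes and salicylates) and aryne insertions into epoxide C–O bonds that give 2,3-dihydrobenzofurans. The five-membered ring is closed by 5-exo-trig attack of the aryl anion on the aldehyde. C2 is carried in unchanged from 15 because no bond to it is broken, and C3 is set under substrate control by C2: the forming alkoxide oxygen should turn away from the isopropenyl group, which would give the 2,3-trans (3S) alcohol. The step needs regioselective addition to the unsymmetrical aryne, secured by the C4 chlorine, whose inductive pull distorts the aryne so that the nucleophile attacks the distal carbon and the negative charge develops on C3a next to chlorine. It also needs ring closure to outrun protonation of the aryl anion and enolisation at C2, which the aprotic solvent, the short tether and the slow release of the alkoxide in the flask are chosen to ensure.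

Step 11
Reactants: 18 (2R,3S)-4-chloro-5-(2-methyl-1,3-dioxolan-2-yl)-2-(prop-1-en-2-yl)-2,3-dihydro-1-benzofuran-3-ol
Product: 20 1-[(2R,3S)-3-hydroxy-2-(prop-1-en-2-yl)-2,3-dihydro-1-benzofuran-5-yl]ethan-1-one, via dechlorinated ketal 19 (not isolated)
Conditions: Pd(OAc)2 (5 mol %), XPhos (10 mol %), HCO2Na, DMF, 80 °C; then 1 M HCl, rt
Reagents that add atoms: water, O
Why: Palladium-catalysed transfer hydrodechlorination: zerovalent palladium bearing the bulky biarylphosphine inserts into the hindered C4–Cl bond, formate supplies hydride with loss of CO2 and reductive elimination forms C4–H without hydrogen gas that would saturate the isopropenyl group, after which dilute acid in the same flask hydrolyses the electron-rich aryl ketal; no stereocenter is involved.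

Step 12
Reactants: 20 1-[(2R,3S)-3-hydroxy-2-(prop-1-en-2-yl)-2,3-dihydro-1-benzofuran-5-yl]ethan-1-one; 21 3-methylbutanoic acid
Product: 22 (2R,3R)-5-acetyl-2-(prop-1-en-2-yl)-2,3-dihydro-1-benzofuran-3-yl 3-methylbutanoate
Conditions: PPh3, DIAD, THF, 0 °C to rt
Reagents that add atoms: none
Why: Mitsunobu esterification: the carboxylate displaces the oxyphosphonium group at C3 with inversion (SN2), turning the 3S (trans) alcohol into the 3R (cis) ester, while anti elimination to the benzofuran is disfavoured because the C2 hydrogen is syn to the leaving group and ionisation is slowed by the acetyl group para to O1.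

Step 13
Reactants: 22 (2R,3R)-5-acetyl-2-(prop-1-en-2-yl)-2,3-dihydro-1-benzofuran-3-yl 3-methylbutanoate
Product: 23 (2R,3R)-5-[(1R)-1-hydroxyethyl]-2-(prop-1-en-2-yl)-2,3-dihydro-1-benzofuran-3-yl 3-methylbutanoate
Conditions: (S)-2-methyl-CBS-oxazaborolidine (20 mol %), catecholborane, toluene, −78 °C
Reagents that add atoms: none
Why: Corey–Bakshi–Shibata reduction: the (S)-oxazaborolidine activates catecholborane and the ketone so that hydride is delivered to the face giving the (R)-carbinol (aryl large, methyl small) under catalyst control, and catecholborane at −78 °C neither hydroborates the isopropenyl group nor reduces the ester.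

Step 14
Reactants: 23 (2R,3R)-5-[(1R)-1-hydroxyethyl]-2-(prop-1-en-2-yl)-2,3-dihydro-1-benzofuran-3-yl 3-methylbutanoate; 24 (2R)-2-methylbutanoic acid
Product: 25 (1R)-1-[(2R,3R)-3-(3-methylbutanoyloxy)-2-(prop-1-en-2-yl)-2,3-dihydro-1-benzofuran-5-yl]ethyl (2R)-2-methylbutanoate
Conditions: DCC, DMAP (cat.), CH2Cl2, 0 °C
Reagents that add atoms: none
Why: Steglich esterification acylates the carbinol oxygen, so the benzylic stereocenter is retained, and the α-stereocenter of the acid, which carries only alkyl groups, should not epimerise with catalytic DMAP at 0 °C.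

Step 15
Reactants: 25 (1R)-1-[(2R,3R)-3-(3-methylbutanoyloxy)-2-(prop-1-en-2-yl)-2,3-dihydro-1-benzofuran-5-yl]ethyl (2R)-2-methylbutanoate
Product: 27 (1R)-1-[(2R,3R)-3-(3-methylbutanoyloxy)-2-(3-oxoprop-1-en-2-yl)-2,3-dihydro-1-benzofuran-5-yl]ethyl (2R)-2-methylbutanoate, via allylic alcohol 26 (not isolated)
Conditions: SeO2, 1,4-dioxane, 80 °C
Reagents that add atoms: selenium dioxide, O=[Se]=O
Why: Riley oxidation: ene reaction of SeO2 at the terminal CH2 and [2,3]-sigmatropic shift hydroxylate the vinylic methyl group (methyl is preferred over the oxygen-bearing C2–H of the 1,1-disubstituted alkene) and the allylic alcohol is oxidised further to the enal by the same reagent; no stereocenter is touched.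

Compound list
1 | 1-(2-chloro-4-hydroxyphenyl)ethan-1-one | CC(=O)c1ccc(O)cc1Cl | starting material
2 | 4-acetyl-3-chlorophenyl N-(propan-2-yl)carbamate | CC(=O)c1ccc(OC(=O)NC(C)C)cc1Cl | intermediate
3 | 3-chloro-4-(2-methyl-1,3-dioxolan-2-yl)phenyl N-(propan-2-yl)carbamate | CC1(OCCO1)c1ccc(OC(=O)NC(C)C)cc1Cl | intermediate
4 | 3-chloro-4-(2-methyl-1,3-dioxolan-2-yl)phenyl N-(tert-butyldimethylsilyl)-N-(propan-2-yl)carbamate | CC1(OCCO1)c1ccc(OC(=O)N(C(C)C)[Si](C)(C)C(C)(C)C)cc1Cl | intermediate
5 | 3-chloro-4-(2-methyl-1,3-dioxolan-2-yl)-2-(trimethylsilyl)phenyl N-(tert-butyldimethylsilyl)-N-(propan-2-yl)carbamate | CC1(OCCO1)c1ccc(OC(=O)N(C(C)C)[Si](C)(C)C(C)(C)C)c([Si](C)(C)C)c1Cl | intermediate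
6 | 3-chloro-4-(2-methyl-1,3-dioxolan-2-yl)-2-(trimethylsilyl)phenyl N-(propan-2-yl)carbamate | CC1(OCCO1)c1ccc(OC(=O)NC(C)C)c([Si](C)(C)C)c1Cl | intermediate
7 | 3-chloro-4-(2-methyl-1,3-dioxolan-2-yl)-2-(trimethylsilyl)phenol | CC1(OCCO1)c1ccc(O)c([Si](C)(C)C)c1Cl | intermediate
8 | 3-chloro-4-(2-methyl-1,3-dioxolan-2-yl)-2-(trimethylsilyl)phenyl trifluoromethanesulfonate | CC1(OCCO1)c1ccc(OS(=O)(=O)C(F)(F)F)c([Si](C)(C)C)c1Cl | intermediate
9 | methyl (4S)-2,2-dimethyl-1,3-dioxolane-4-carboxylate | COC(=O)[C@@H]1COC(C)(C)O1 | starting material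
10 | 1-[(4S)-2,2-dimethyl-1,3-dioxolan-4-yl]ethan-1-one | CC(=O)[C@@H]1COC(C)(C)O1 | intermediate
11 | 2-[(4S)-2,2-dimethyl-1,3-dioxolan-4-yl]propan-2-ol | CC(C)(O)[C@@H]1COC(C)(C)O1 | intermediate
12 | (4R)-2,2-dimethyl-4-(prop-1-en-2-yl)-1,3-dioxolane | C=C(C)[C@@H]1COC(C)(C)O1 | intermediate
13 | (2R)-3-methylbut-3-ene-1,2-diol | C=C(C)[C@@H](O)CO | intermediate
14 | (2R)-3-methyl-1,2-bis(triethylsilyloxy)but-3-ene | C=C(C)[C@@H](O[Si](CC)(CC)CC)CO[Si](CC)(CC)CC | intermediate
15 | (2R)-3-methyl-2-(triethylsilyloxy)but-3-enal | C=C(C)[C@@H](O[Si](CC)(CC)CC)C=O | intermediate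
16 | 3-chloro-4-(2-methyl-1,3-dioxolan-2-yl)benzyne | CC1(OCCO1)C1=C(Cl)C#CC=C1 | intermediate
17 | (2R)-2-hydroxy-3-methylbut-3-enal (present as its cesium alkoxide) | C=C(C)[C@@H](O)C=O | intermediate
18 | (2R,3S)-4-chloro-5-(2-methyl-1,3-dioxolan-2-yl)-2-(prop-1-en-2-yl)-2,3-dihydro-1-benzofuran-3-ol (2,3-trans) | C=C(C)[C@H]1Oc2ccc(C3(C)OCCO3)c(Cl)c2[C@@H]1O | intermediate
19 | (2R,3S)-5-(2-methyl-1,3-dioxolan-2-yl)-2-(prop-1-en-2-yl)-2,3-dihydro-1-benzofuran-3-ol | C=C(C)[C@H]1Oc2ccc(C3(C)OCCO3)cc2[C@@H]1O | intermediate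
20 | 1-[(2R,3S)-3-hydroxy-2-(prop-1-en-2-yl)-2,3-dihydro-1-benzofuran-5-yl]ethan-1-one | C=C(C)[C@H]1Oc2ccc(C(C)=O)cc2[C@@H]1O | intermediate
21 | 3-methylbutanoic acid | CC(C)CC(=O)O | starting material
22 | (2R,3R)-5-acetyl-2-(prop-1-en-2-yl)-2,3-dihydro-1-benzofuran-3-yl 3-methylbutanoate (2,3-cis) | C=C(C)[C@H]1Oc2ccc(C(C)=O)cc2[C@H]1OC(=O)CC(C)C | intermediate
23 | (2R,3R)-5-[(1R)-1-hydroxyethyl]-2-(prop-1-en-2-yl)-2,3-dihydro-1-benzofuran-3-yl 3-methylbutanoate | C=C(C)[C@H]1Oc2ccc([C@@H](C)O)cc2[C@H]1OC(=O)CC(C)C | intermediate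
24 | (2R)-2-methylbutanoic acid | CC[C@@H](C)C(=O)O | starting material
25 | (1R)-1-[(2R,3R)-3-(3-methylbutanoyloxy)-2-(prop-1-en-2-yl)-2,3-dihydro-1-benzofuran-5-yl]ethyl (2R)-2-methylbutanoate | C=C(C)[C@H]1Oc2ccc([C@@H](C)OC(=O)[C@H](C)CC)cc2[C@H]1OC(=O)CC(C)C | intermediate
26 | (1R)-1-[(2R,3R)-2-(3-hydroxyprop-1-en-2-yl)-3-(3-methylbutanoyloxy)-2,3-dihydro-1-benzofuran-5-yl]ethyl (2R)-2-methylbutanoate | C=C(CO)[C@H]1Oc2ccc([C@@H](C)OC(=O)[C@H](C)CC)cc2[C@H]1OC(=O)CC(C)C | intermediate
27 | (1R)-1-[(2R,3R)-3-(3-methylbutanoyloxy)-2-(3-oxoprop-1-en-2-yl)-2,3-dihydro-1-benzofuran-5-yl]ethyl (2R)-2-methylbutanoate | C=C(C=O)[C@H]1Oc2ccc([C@@H](C)OC(=O)[C@H](C)CC)cc2[C@H]1OC(=O)CC(C)C | target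

Total step count: 15. Longest linear sequence: 11 steps (steps 5 to 9 from ester 9, then steps 10 to 15).

Steps most likely to fail

First, step 10 (the annulation). The unmasked hydroxy aldehyde may enolise or condense with itself before it meets the aryne, the aryl anion may be protonated before it closes the ring, or the facial selectivity at C3 may be low. The fallback makes the two bonds one after the other by known reactions. It sets out from diol 13: tritylation of the primary hydroxyl (TrCl, pyridine) gives (2R)-3-methyl-1-(triphenylmethoxy)but-3-en-2-ol F1. Its sodium alkoxide (NaH, DMF, 0 °C) displaces fluoride from commercial 1-(4-fluoro-3-iodophenyl)ethan-1-one (CC(=O)c1ccc(F)c(I)c1) in an SNAr reaction that forms C7a–O1 with retention at C2 and gives 1-[3-iodo-4-{[(2R)-3-methyl-1-(triphenylmethoxy)but-3-en-2-yl]oxy}phenyl]ethan-1-one F2. Detritylation (p-TsOH, MeOH–CH2Cl2) gives 1-[4-{[(2R)-1-hydroxy-3-methylbut-3-en-2-yl]oxy}-3-iodophenyl]ethan-1-one F3, and Dess–Martin oxidation gives (2R)-2-(4-acetyl-2-iodophenoxy)-3-methylbut-3-enal F4. An intramolecular Nozaki–Hiyama–Kishi reaction (CrCl2, NiCl2 cat., DMF), which leaves the methyl ketone alone, then closes C3a–C3 and comes back to the route at keto alcohol 20.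

Second, step 11 (removal of chlorine). Zerovalent palladium may ionise the allylic C2–O1 ether and hydride capture would then open the ring, or insertion into the doubly ortho-substituted C–Cl bond may be too slow. The fallback avoids a transition metal and makes no new compound (F0). It sets out from 18: the hydroxyl is deprotonated (n-BuLi, THF, −78 °C), the C–Cl bond is reductively lithiated with lithium 4,4'-di-tert-butylbiphenylide (2.2 equiv, −78 °C) and the aryllithium is quenched with MeOH. This comes back to the route at 19, which is hydrolysed with 1 M HCl as in step 11.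

Third, step 12 (inversion at C3). The activated alcohol may ionise at the benzylic carbon, which would lose the inversion, or eliminate towards the aromatic benzofuran, and displacement syn to the isopropenyl group may be slow. The fallback inverts C3 by oxidation and reduction at the ketal stage. It sets out from 19, isolated by leaving out the acid treatment of step 11. Dess–Martin periodinane with NaHCO3 gives (2R)-5-(2-methyl-1,3-dioxolan-2-yl)-2-(prop-1-en-2-yl)-1-benzofuran-3(2H)-one F5. This is reduced at once with NaBH4 in MeOH–CH2Cl2 at −78 °C, hydride entering anti to the C2 substituent, to (2R,3R)-5-(2-methyl-1,3-dioxolan-2-yl)-2-(prop-1-en-2-yl)-2,3-dihydro-1-benzofuran-3-ol F6. Acylation with acid 21 (DCC, DMAP) gives (2R,3R)-5-(2-methyl-1,3-dioxolan-2-yl)-2-(prop-1-en-2-yl)-2,3-dihydro-1-benzofuran-3-yl 3-methylbutanoate F7, and ketal hydrolysis (AcOH–THF–H2O, rt) comes back to the route at 22.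

Further compounds
F1 | step 10 | (2R)-3-methyl-1-(triphenylmethoxy)but-3-en-2-ol | C=C(C)[C@@H](O)COC(c1ccccc1)(c1ccccc1)c1ccccc1
F2 | step 10 | 1-[3-iodo-4-{[(2R)-3-methyl-1-(triphenylmethoxy)but-3-en-2-yl]oxy}phenyl]ethan-1-one | C=C(C)[C@@H](Oc1ccc(C(C)=O)cc1I)COC(c1ccccc1)(c1ccccc1)c1ccccc1
F3 | step 10 | 1-[4-{[(2R)-1-hydroxy-3-methylbut-3-en-2-yl]oxy}-3-iodophenyl]ethan-1-one | C=C(C)[C@@H](Oc1ccc(C(C)=O)cc1I)CO
F4 | step 10 | (2R)-2-(4-acetyl-2-iodophenoxy)-3-methylbut-3-enal | C=C(C)[C@@H](Oc1ccc(C(C)=O)cc1I)C=O
F0 | step 11 | none | none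
F5 | step 12 | (2R)-5-(2-methyl-1,3-dioxolan-2-yl)-2-(prop-1-en-2-yl)-1-benzofuran-3(2H)-one | C=C(C)[C@H]1Oc2ccc(C3(C)OCCO3)cc2C1=O
F6 | step 12 | (2R,3R)-5-(2-methyl-1,3-dioxolan-2-yl)-2-(prop-1-en-2-yl)-2,3-dihydro-1-benzofuran-3-ol | C=C(C)[C@H]1Oc2ccc(C3(C)OCCO3)cc2[C@H]1O
F7 | step 12 | (2R,3R)-5-(2-methyl-1,3-dioxolan-2-yl)-2-(prop-1-en-2-yl)-2,3-dihydro-1-benzofuran-3-yl 3-methylbutanoate | C=C(C)[C@H]1Oc2ccc(C3(C)OCCO3)cc2[C@H]1OC(=O)CC(C)C
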